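**Retrosynthetic overview**

1. The C15 acid comes from a primary alcohol in the last step; the C19 acetate and the quaternary C4 come from a C19 aldehyde, itself made from a C4 ketone (methoxymethylene Wittig, hydrolysis, equatorial methylation of the aldehyde enolate).
2. C9–C11 is made by 1,2-addition of an organocerium from (R)-citronellol (C13 stereocentre) to a C9 enone; palladium/formate hydrogenolysis of the tertiary allylic carbonate then puts H on C9 and keeps C7=C8.
3. Ring A is disconnected at C2–C3 as an intramolecular aldol of a C4 methyl ketone (C3 is its methyl group) onto a C2 aldehyde; both carbonyls come from one double ozonolysis of 6-allyl-6-methylcarvone.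
4. Enabling feature: in ring A the C2 carbinol is β to the quaternary C4. If the two exocyclic carbons on C4 (C18, C19) are exchanged for a carbonyl oxygen, C2–C3 is the bond of a β-hydroxy ketone, and the C4(=O)–C3 unit maps onto the isopropenyl group of carvone.
5. Ring order: ring B is bought as (S)-carvone (C5) and given the quaternary C10 by two α′-alkylations; ring A is closed in the key step; the side chain follows.

Key step: step 3

Remark: labdane numbering is used (ring A = C1–C5 and C10, ring B = C5–C10, side chain C11–C16, C17 on C8, C18 and C19 on C4, C20 on C10). Mixtures that converge in a later step (C10 epimers of 2, E/Z isomers at C4=C19, C4 epimers of 17) are carried on unseparated and are written without that stereo descriptor.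

**Route**

Step 1
Reactants: 1 (S)-(+)-carvone
Product: 2 trans-6-methylcarvone (with some cis epimer)
Conditions: LiN(i-Pr)2, THF, −78 °C; MeI, −78 → 0 °C
Reagents that add atoms: iodomethane, CI
Why: Kinetic α′-deprotonation of the enone and SN2 methylation of the lithium enolate (ketone enolate alkylation) should give the 6-methyl compound, whose new centre is planarised again in step 2, so its configuration does not matter.

Step 2
Reactants: 2 trans-6-methylcarvone
Product: 3 6-allyl-6-methylcarvone (allyl trans to isopropenyl)
Conditions: LiN(i-Pr)2, THF, −78 °C; allyl bromide, DMPU, −78 → 0 °C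
Reagents that add atoms: allyl bromide, C=CCBr
Why: Enolate alkylation again: allyl bromide should attack the tetrasubstituted α′-enolate anti to the neighbouring isopropenyl group (1,2-induction from C5), which sets quaternary C10 with the future C1 trans to the future C4 and the methyl group cis to it.

Step 3
Reactants: 3 6-allyl-6-methylcarvone
Product: 5 trans-fused ring-A ketol, via keto-aldehyde 4 (not isolated)
Conditions: O3, CH2Cl2/MeOH, NaHCO3, Sudan Red 7B, −78 °C; Me2S, → rt; solvent change; the substrate-matched enantiomer of proline (30 mol %), DMSO, rt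
Reagents that add atoms: ozone, [O-][O+]=O
Why: Ozone attacks the two electron-rich C=C bonds (allyl, isopropenyl) much faster than the electron-poor trisubstituted enone C7=C8, and reductive work-up leaves the 1,5-keto-aldehyde 4, in which the former isopropenyl methyl group is the α-methyl (C3) of a C4 methyl ketone. Proline forms the enamine on C3, which adds to the acid-activated C2 aldehyde; the closest known reaction types are the proline-mediated intramolecular (Hajos–Parrish-type) aldol and the ketone-to-aldehyde enamine aldol. Ring A closes in 6-(enolendo)-exo-trig mode through a chair in which the C10–C1 and C5–C4 bonds are trans-diequatorial on ring B, so the trans-decalin follows from the C5/C10 relationship fixed in step 2. The new C2 stereocentre is substrate-controlled: the carbinol oxygen takes the equatorial position because the axial one is syn-diaxial to the C10 methyl group, and reversibility of the aldol (and of C5 epimerisation α to the C4 ketone) drains material into the same trans-fused, equatorial ketol. The step needs chemoselective ozonolysis, C–C bond formation only between C3 and C2, and no dehydration; these are secured by the indicator dye at −78 °C, by ring size (every other enamine/carbonyl pairing would give a three-, four- or strained five-membered ring) and by the acid-free conditions at room temperature.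

Step 4
Reactants: 5 trans-fused ring-A ketol
Product: 6 ketol TBS ether
Conditions: TBSCl, imidazole, DMF, rt
Reagents that add atoms: tert-butyldimethylsilyl chloride, CC(C)(C)[Si](C)(C)Cl
Why: Imidazole-promoted silylation of the only hydroxyl group protects the ketol against retro-aldol and elimination in the basic steps that follow, and the mild base should not trigger β-elimination.

Step 5
Reactants: 6 ketol TBS ether
Product: 7 C4 methoxymethylene enone (E/Z mixture)
Conditions: MeOCH2PPh3Cl, KN(SiMe3)2, THF, 0 °C; then 6, 0 °C → rt
Reagents that add atoms: (methoxymethyl)triphenylphosphonium chloride, COC[P+](c1ccccc1)(c1ccccc1)c1ccccc1.[Cl-]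
Why: Wittig olefination with the non-stabilised methoxymethylene ylide should take place at the saturated C4 ketone and spare the hindered, conjugated C9 carbonyl, which adds C19 as an enol ether, an aldehyde equivalent that is inert to the organometallic and palladium steps.

Step 6
Reactants: 8 (R)-(+)-citronellol
Product: 9 (R)-citronellol TIPS ether
Conditions: TIPSCl, imidazole, DMF, rt
Reagents that add atoms: triisopropylsilyl chloride, CC(C)[Si](Cl)(C(C)C)C(C)C
Why: Standard silylation of the primary alcohol; the C13 stereocentre of the side chain is bought with the starting material.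

Step 7
Reactants: 9 (R)-citronellol TIPS ether
Product: 10 (R)-4-methyl-6-(triisopropylsilyloxy)hexanoic acid
Conditions: RuCl3·xH2O (cat.), NaIO4, CCl4/MeCN/H2O, rt
Reagents that add atoms: sodium periodate, [Na+].[O-]I(=O)(=O)=O; water, O
Why: RuO4 generated in situ cleaves the trisubstituted double bond and oxidises the resulting aldehyde on to the acid (oxidative alkene cleavage), while the silyl ether and the remote stereocentre are untouched.

Step 8
Reactants: 10 (R)-4-methyl-6-(triisopropylsilyloxy)hexanoic acid
Product: 11 (S)-5-iodo-3-methylpentyl TIPS ether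
Conditions: PhI(OAc)2, I2, cyclohexane, tungsten lamp, reflux
Reagents that add atoms: iodine, II
Why: Iododecarboxylation through the acyl hypoiodite (radical halodecarboxylation of Hunsdiecker type) shortens the chain by one carbon and gives the primary iodide, the radical being two carbons away from the stereocentre.

Step 9
Reactants: 7 C4 methoxymethylene enone; 11 (S)-5-iodo-3-methylpentyl TIPS ether
Product: 15 tertiary allylic methyl carbonate, via organolithium 12 (not isolated), via organocerium 13 (not isolated), via cerium alkoxide 14 (not isolated)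
Conditions: 11, t-BuLi (2.1 equiv), Et2O, −78 °C; CeCl3, THF, −78 °C; 7, −78 °C; ClCO2Me, −78 → 0 °C
Reagents that add atoms: methyl chloroformate, COC(Cl)=O
Why: Iodine–lithium exchange and transmetalation give a weakly basic organocerium that should add 1,2 to the hindered enone from the face anti to the axial C10 methyl group (carbonyl addition), so that oxygen ends cis to that methyl group, and the alkoxide is trapped as the carbonate in the same flask.

Step 10
Reactants: 15 tertiary allylic methyl carbonate
Product: 16 19-methoxy-18-norlabda-4(19),7-diene 2-TBS 15-TIPS bis-ether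
Conditions: Pd(OAc)2 (5 mol %), n-Bu3P (20 mol %), HCO2H, Et3N, THF, 40 °C
Reagents that add atoms: none
Why: Zerovalent palladium formed from Pd(OAc)2 and n-Bu3P ionises the tertiary allylic carbonate anti to the leaving group, and the σ-allyl palladium formate bound at the less hindered C7 loses CO2 and delivers hydride to the more substituted terminus C9 on the palladium face (formate hydrogenolysis of allylic carbonates), which should place H on C9 anti to the C10 methyl group and leave the double bond at C7=C8.

Step 11
Reactants: 16 19-methoxy-18-norlabda-4(19),7-diene bis-ether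
Product: 17 C19 aldehyde (C4 epimers)
Conditions: (CO2H)2, THF/H2O, rt
Reagents that add atoms: water, O
Why: Acid-catalysed hydrolysis of the enol ether under conditions that should spare the silyl ethers and the trisubstituted alkene; the C4 epimer ratio is irrelevant because C4 is enolised in step 12.

Step 12
Reactants: 17 C19 aldehyde
Product: 18 quaternary C19 aldehyde
Conditions: t-BuOK, THF, −20 °C; MeI, → 0 °C
Reagents that add atoms: iodomethane, CI
Why: Alkylation of the potassium enolate of the α-branched aldehyde: methyl iodide should attack C4 from the equatorial face, away from the syn-axial C10 methyl group, as known for C4 ester and aldehyde enolates of 10-methyl-trans-decalins, so that the formyl group (C19) ends axial and the new methyl group (C18) equatorial.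

Step 13
Reactants: 18 quaternary C19 aldehyde
Product: 19 C19 alcohol
Conditions: NaBH4, MeOH/THF, 0 °C
Reagents that add atoms: none
Why: Borohydride reduction of the neopentyl aldehyde; no other group in 18 is reducible under these conditions.

Step 14
Reactants: 19 C19 alcohol
Product: 20 C19 acetate bis-silyl ether
Conditions: Ac2O, DMAP (cat.), pyridine, rt
Reagents that add atoms: acetic anhydride, CC(=O)OC(C)=O
Why: Nucleophile-catalysed acylation of the only free hydroxyl group.

Step 15
Reactants: 20 C19 acetate bis-silyl ether
Product: 21 2,15-diol 19-acetate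
Conditions: HF·pyridine, THF/pyridine, 0 °C → rt
Reagents that add atoms: none
Why: Fluoride cleaves both silyl ethers, and the slightly acidic reagent should leave the acetate in place without acyl migration.

Step 16
Reactants: 21 2,15-diol 19-acetate
Product: 22 target acid
Conditions: TEMPO (cat.), PhI(OAc)2, MeCN/H2O, rt
Reagents that add atoms: water, O
Why: Oxoammonium oxidation: TEMPO/PhI(OAc)2 in wet acetonitrile should take the unhindered primary alcohol through the aldehyde hydrate to the acid much faster than it attacks the secondary C2 carbinol, and alkene and acetate are inert.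

**Compound list**

1 | (S)-(+)-carvone, (5S)-2-methyl-5-(prop-1-en-2-yl)cyclohex-2-en-1-one | C=C(C)[C@H]1CC=C(C)C(=O)C1 | starting material
2 | trans-6-methylcarvone, (5S,6R)-2,6-dimethyl-5-(prop-1-en-2-yl)cyclohex-2-en-1-one (major epimer) | C[C@H]1C(=O)C(C)=CC[C@@H]1C(C)=C | intermediate
3 | 6-allyl-6-methylcarvone, (5R,6R)-6-allyl-2,6-dimethyl-5-(prop-1-en-2-yl)cyclohex-2-en-1-one, allyl trans to isopropenyl | C=CC[C@@]1(C)C(=O)C(C)=CC[C@@H]1C(C)=C | intermediate
4 | keto-aldehyde, 2-(6-acetyl-1,3-dimethyl-2-oxocyclohex-3-en-1-yl)acetaldehyde, acetyl trans to the CH2CHO arm | O=CC[C@@]1(C)C(=O)C(C)=CC[C@@H]1C(C)=O | intermediate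
5 | ring-A ketol, trans-fused 3-hydroxy-4a,6-dimethyl-2,3,4,4a,8,8a-hexahydronaphthalene-1,5-dione, hydroxyl equatorial and trans to the angular methyl (labdane C2-OH, C4 and C9 ketones, C7=C8) | O=C1C[C@@H](O)C[C@@]2(C)C(=O)C(C)=CC[C@H]12 | intermediate
6 | TBS ether of ketol 5 | O=C1C[C@@H](O[Si](C)(C)C(C)(C)C)C[C@@]2(C)C(=O)C(C)=CC[C@H]12 | intermediate
7 | C4 methoxymethylene enone, C4=CH(OMe) enol ether of 6 with C9 enone intact (E/Z mixture) | COC=C1C[C@@H](O[Si](C)(C)C(C)(C)C)C[C@@]2(C)C(=O)C(C)=CC[C@H]12 | intermediate
8 | (R)-(+)-citronellol, (3R)-3,7-dimethyloct-6-en-1-ol | CC(C)=CCC[C@@H](C)CCO | starting material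
9 | (R)-citronellol triisopropylsilyl ether | CC(C)=CCC[C@@H](C)CCO[Si](C(C)C)(C(C)C)C(C)C | intermediate
10 | (R)-4-methyl-6-(triisopropylsilyloxy)hexanoic acid | OC(=O)CC[C@@H](C)CCO[Si](C(C)C)(C(C)C)C(C)C | intermediate
11 | (S)-5-iodo-3-methylpentyl triisopropylsilyl ether | ICC[C@@H](C)CCO[Si](C(C)C)(C(C)C)C(C)C | intermediate
12 | organolithium, (R)-3-methyl-5-(triisopropylsilyloxy)pentyllithium | [Li]CC[C@@H](C)CCO[Si](C(C)C)(C(C)C)C(C)C | intermediate
13 | organocerium, dichloro[(S)-3-methyl-5-(triisopropylsilyloxy)pentyl]cerium | Cl[Ce](Cl)CC[C@@H](C)CCO[Si](C(C)C)(C(C)C)C(C)C | intermediate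
14 | cerium alkoxide of the C9 adduct, oxygen cis and side chain trans to the C10 methyl | COC=C1C[C@@H](O[Si](C)(C)C(C)(C)C)C[C@@]2(C)[C@](CC[C@@H](C)CCO[Si](C(C)C)(C(C)C)C(C)C)(O[Ce](Cl)Cl)C(C)=CC[C@H]12 | intermediate
15 | tertiary allylic methyl carbonate at C9, carbonate oxygen cis to the C10 methyl | COC=C1C[C@@H](O[Si](C)(C)C(C)(C)C)C[C@@]2(C)[C@](CC[C@@H](C)CCO[Si](C(C)C)(C(C)C)C(C)C)(OC(=O)OC)C(C)=CC[C@H]12 | intermediate
16 | 19-methoxy-18-norlabda-4(19),7-diene with 2-OTBS and 15-OTIPS, 9-H anti to the C10 methyl (E/Z mixture at C4=C19) | COC=C1C[C@@H](O[Si](C)(C)C(C)(C)C)C[C@@]2(C)[C@H](CC[C@@H](C)CCO[Si](C(C)C)(C(C)C)C(C)C)C(C)=CC[C@H]12 | intermediate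
17 | C19 aldehyde, 2-OTBS-15-OTIPS-18-norlabd-7-en-19-al (C4 epimers) | O=CC1C[C@@H](O[Si](C)(C)C(C)(C)C)C[C@@]2(C)[C@H](CC[C@@H](C)CCO[Si](C(C)C)(C(C)C)C(C)C)C(C)=CC[C@H]12 | intermediate
18 | quaternary C19 aldehyde, 2-OTBS-15-OTIPS-labd-7-en-19-al, formyl axial and cis to the C10 methyl | O=C[C@]1(C)C[C@@H](O[Si](C)(C)C(C)(C)C)C[C@@]2(C)[C@H](CC[C@@H](C)CCO[Si](C(C)C)(C(C)C)C(C)C)C(C)=CC[C@H]12 | intermediate
19 | C19 alcohol, 2-OTBS-15-OTIPS-labd-7-en-19-ol | OC[C@]1(C)C[C@@H](O[Si](C)(C)C(C)(C)C)C[C@@]2(C)[C@H](CC[C@@H](C)CCO[Si](C(C)C)(C(C)C)C(C)C)C(C)=CC[C@H]12 | intermediate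
20 | C19 acetate bis-silyl ether | CC(=O)OC[C@]1(C)C[C@@H](O[Si](C)(C)C(C)(C)C)C[C@@]2(C)[C@H](CC[C@@H](C)CCO[Si](C(C)C)(C(C)C)C(C)C)C(C)=CC[C@H]12 | intermediate
21 | 2,15-diol 19-acetate, 19-acetoxylabd-7-ene-2,15-diol | CC(=O)OC[C@]1(C)C[C@@H](O)C[C@@]2(C)[C@H](CC[C@@H](C)CCO)C(C)=CC[C@H]12 | intermediate
22 | CNP0162900.1, 19-acetoxy-2-hydroxylabd-7-en-15-oic acid in the configuration given | CC(=O)OC[C@]1(C)C[C@@H](O)C[C@@]2(C)[C@H](CC[C@@H](C)CC(=O)O)C(C)=CC[C@H]12 | target

**Step count and risks**

Total step count: 16. Longest linear sequence: 13 steps (steps 1–5 and 9–16, from (S)-carvone).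

Step 3 (ozonolysis and aldol). What may go wrong: ozone also attacks the enone double bond, or the ketol loses water, or the aldehyde oligomerises under amine catalysis. The fallback sets out from 3 and comes back at 5. The two electron-rich double bonds are cleaved with OsO4 (cat.), NaIO4 and 2,6-lutidine in dioxane/water to give 4, which is isolated. Pyrrolidine and AcOH in toluene at 60 °C then close the same C2–C3 bond as a deliberate aldol condensation to the trans-fused ring-A enone, enedione F1. Copper-catalysed conjugate borylation (CuCl, NaOt-Bu, bis(pinacolato)diboron, MeOH, THF, rt) should add boron to C2 of the less substituted ring-A enone, from the face anti to the C10 methyl group, to give β-boryl ketone F2. NaBO3·4H2O in THF/water oxidises the C–B bond with retention and returns the equatorial ketol 5.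

Step 10 (allylic hydrogenolysis). What may go wrong: hydride transfer to C7 instead of C9, β-hydride elimination to dienes, or poor facial selectivity in the preceding addition, so that C9 is set wrongly. The fallback sets out from 7 (with 11) and comes back at 16. The organocerium addition of step 9 is quenched with aqueous NH4Cl instead of the chloroformate to give the tertiary allylic alcohol F3. Ph3SiOReO3 (cat.) in Et2O at 0 °C should shift the hydroxyl group suprafacially to C7 and give the secondary allylic alcohol F4 with a C8=C9 double bond. Mitsunobu reaction with o-nitrobenzenesulfonylhydrazide (PPh3, diethyl azodicarboxylate, THF, −30 °C → rt) inverts C7; the allylic diazene formed on loss of sulfinic acid expels N2 in a retro-ene reaction that delivers H to C9 anti to the C10 methyl group and moves the double bond to C7=C8, which gives 16.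

Step 12 (methylation at C4). What may go wrong: O-methylation of the aldehyde enolate or poor facial selectivity at C4. The fallback sets out from 17 and comes back at 19, so that 18 and step 13 are bypassed. Pinnick oxidation (NaClO2, NaH2PO4, 2-methyl-2-butene, t-BuOH/water) gives the C19 acid F5, and MeI/K2CO3 in DMF gives its methyl ester F6. LiN(i-Pr)2 and then MeI in THF (−78 → 0 °C) give the quaternary ester F7 by the well-precedented equatorial methylation of C4 ester enolates, and LiAlH4 in THF reduces it to 19.

**Further compounds**

F1 | step 3 | enedione, trans-fused 4a,6-dimethyl-4a,8a-dihydronaphthalene-1,5(4H,8H)-dione (ring-A enone C2=C3–C4=O) | O=C1C=CC[C@@]2(C)C(=O)C(C)=CC[C@H]12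
F2 | step 3 | β-boryl ketone, C2 pinacolboronate of the ring-A ketone, boron equatorial | O=C1C[C@@H](B3OC(C)(C)C(C)(C)O3)C[C@@]2(C)C(=O)C(C)=CC[C@H]12
F3 | step 10 | tertiary allylic alcohol at C9, hydroxyl cis to the C10 methyl | COC=C1C[C@@H](O[Si](C)(C)C(C)(C)C)C[C@@]2(C)[C@](CC[C@@H](C)CCO[Si](C(C)C)(C(C)C)C(C)C)(O)C(C)=CC[C@H]12
F4 | step 10 | secondary allylic alcohol at C7 with C8=C9 double bond, hydroxyl cis to the C10 methyl | COC=C1C[C@@H](O[Si](C)(C)C(C)(C)C)C[C@@]2(C)C(CC[C@@H](C)CCO[Si](C(C)C)(C(C)C)C(C)C)=C(C)[C@H](O)C[C@H]12
F5 | step 12 | C19 acid (C4 epimers) | OC(=O)C1C[C@@H](O[Si](C)(C)C(C)(C)C)C[C@@]2(C)[C@H](CC[C@@H](C)CCO[Si](C(C)C)(C(C)C)C(C)C)C(C)=CC[C@H]12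
F6 | step 12 | C19 methyl ester (C4 epimers) | COC(=O)C1C[C@@H](O[Si](C)(C)C(C)(C)C)C[C@@]2(C)[C@H](CC[C@@H](C)CCO[Si](C(C)C)(C(C)C)C(C)C)C(C)=CC[C@H]12
F7 | step 12 | quaternary C19 methyl ester, ester axial and cis to the C10 methyl | COC(=O)[C@]1(C)C[C@@H](O[Si](C)(C)C(C)(C)C)C[C@@]2(C)[C@H](CC[C@@H](C)CCO[Si](C(C)C)(C(C)C)C(C)C)C(C)=CC[C@H]12
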